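**Retrosynthetic overview**

1. Last, C3=C4 of a 4-aryl-flav-3-ene is hydrogenated anti to ring B (sets C4, 2,4-cis) while all five benzyl ethers are cleaved; before that, the C4–aryl bond to the phloroglucinol ring (ring D) is made by Suzuki–Miyaura coupling of a flav-3-en-4-yl triflate.
2. The triflate comes from a (2R)-flavanone, whose C2 is set by asymmetric hydrogenation of an achiral flavone.
3. The flavone is cut at C3–C2 and at O1–C8a into a 2-fluoro-4-(benzyloxy)acetophenone (ring A with C4 and C3) and a ring B benzoate (C2 with its carbonyl oxygen as O1); the forward step is a Claisen condensation followed in the same flask by intramolecular SNAr.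
4. Enabling feature: C4 of ring C sits on C4a of ring A, directly ortho to C8a, the carbon that carries O1. With C4 at the ketone level the C3 methyl is enolisable and a fluorine on C8a is activated for displacement by O1; the ketone later serves as the handle for the aryl group and is removed.
5. Ring order: rings A, B and D are bought as benzenes; ring C is the only ring formed (step 2).

Key step: step 2

Remark on the chemistry: the target is taken as the 2,4-cis flavan (2R,4R) drawn in the SMILES, and in step 3 the antipode of the chiral NHC ligand that leads to the 2R series is the one used.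

**Route**

Step 1
Reactants: 1 1-(2-fluoro-4-hydroxyphenyl)ethan-1-one
Product: 2 1-[4-(benzyloxy)-2-fluorophenyl]ethan-1-one
Conditions: BnBr, K2CO3, acetone, reflux
Reagents that add atoms: benzyl bromide, BrCc1ccccc1
Why: Williamson ether synthesis on the phenoxide (SN2 at the benzylic carbon); carbonate is too weak to drive ketone condensation or displacement of the aryl fluoride, and no stereocentre is involved.

Step 2
Reactants: 2 1-[4-(benzyloxy)-2-fluorophenyl]ethan-1-one; 3 methyl 4-(benzyloxy)benzoate
Product: 5 7-(benzyloxy)-2-[4-(benzyloxy)phenyl]-4H-chromen-4-one, via potassium diketonate 4 (not isolated)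
Conditions: KOtBu (2.2 equiv), THF, 0 °C to rt; then DMSO, 100 °C
Reagents that add atoms: none
Why: KOtBu turns the methyl ketone of 2 into its enolate, whose carbon (the future C3) attacks the ester carbonyl of 3 (the future C2, its oxygen the future O1) and expels methoxide in a crossed Claisen condensation, giving the potassium 1,3-diketonate 4. On heating in DMSO the enolate oxygen on C2 adds to C8a, the fluorine-bearing carbon ortho to the C4 carbonyl, and fluoride leaves from the Meisenheimer-type adduct (intramolecular SNAr). The closest known reaction type is the base-mediated cyclisation of 1-(2-fluorophenyl)-1,3-diketones to flavones, here run in the flask in which the diketone is made. Ring C closes by a 6-endo-trig addition–elimination in which O1 attacks C8a and the C4a–C4=O unit takes up the charge. No stereocentre is formed; the step needs O- over C-cyclisation of the ambident diketonate and intra- over intermolecular displacement of fluoride, and both follow from geometry, because only O1 reaches C8a through a six-membered transition state (C3 would have to close a four-membered ring), while the benzyloxy group at C7 is meta to C8a and does not cancel the activation by the C4 carbonyl.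

Step 3
Reactants: 5 7-(benzyloxy)-2-[4-(benzyloxy)phenyl]-4H-chromen-4-one
Product: 6 (2R)-7-(benzyloxy)-2-[4-(benzyloxy)phenyl]-2,3-dihydro-4H-chromen-4-one
Conditions: H2 (100 bar), Ru(cod)(2-methylallyl)2 (cat.), chiral 1,3-bis[1-(naphthalen-1-yl)ethyl]imidazolinium tetrafluoroborate (cat., antipode giving 2R), KOtBu (cat.), toluene/hexane, rt
Reagents that add atoms: none
Why: Ruthenium–NHC-catalysed asymmetric hydrogenation of the C2=C3 bond of flavones is a known reaction type in which the chiral carbene ligand differentiates the two faces of the vinylogous ester, so hydrogen should be delivered to C2 on the face that gives 2R, while benzyl ethers and the less reactive C4 carbonyl should remain.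

Step 4
Reactants: 6 (2R)-7-(benzyloxy)-2-[4-(benzyloxy)phenyl]-2,3-dihydro-4H-chromen-4-one
Product: 7 (2R)-7-(benzyloxy)-2-[4-(benzyloxy)phenyl]-2H-chromen-4-yl trifluoromethanesulfonate
Conditions: Tf2O, 2,6-di-tert-butyl-4-methylpyridine, CH2Cl2, 0 °C to rt
Reagents that add atoms: trifluoromethanesulfonic anhydride, O=S(=O)(OS(=O)(=O)C(F)(F)F)C(F)(F)F
Why: Enol triflate formation by O-triflation of the electron-rich ketone and loss of a C3 proton to the hindered pyridine avoids a free enolate, and with it the E1cB opening of ring C that would erase C2, so the 2R centre should be carried through untouched.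

Step 5
Reactants: 8 1,3,5-tris(benzyloxy)benzene; 9 dodecanoic acid
Product: 11 1-[2,4,6-tris(benzyloxy)phenyl]dodecan-1-one, via mixed anhydride 10 (not isolated)
Conditions: (CF3CO)2O, CH2Cl2, 0 °C to rt
Reagents that add atoms: none
Why: Friedel–Crafts acylation of the strongly activated triether by the mixed anhydride formed in the flask needs no metal Lewis acid, so the benzyl ethers should survive, and the first acyl group deactivates the ring against a second acylation.

Step 6
Reactants: 11 1-[2,4,6-tris(benzyloxy)phenyl]dodecan-1-one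
Product: 12 1-[2,4,6-tris(benzyloxy)-3-bromophenyl]dodecan-1-one
Conditions: NBS (1.0 equiv), MeCN, 0 °C, dark
Reagents that add atoms: N-bromosuccinimide, O=C1CCC(=O)N1Br
Why: Electrophilic aromatic bromination at one of the two equivalent ring CH positions, each ortho, ortho and para to a benzyloxy group, should be much faster than bromination of the side chain under these polar, light-free conditions, and one equivalent limits it to the monobromide.

Step 7
Reactants: 12 1-[2,4,6-tris(benzyloxy)-3-bromophenyl]dodecan-1-one
Product: 13 1-[2,4,6-tris(benzyloxy)-3-(4,4,5,5-tetramethyl-1,3,2-dioxaborolan-2-yl)phenyl]dodecan-1-one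
Conditions: B2pin2, Pd2(dba)3 (cat.), SPhos, KOAc, 1,4-dioxane, 90 °C
Reagents that add atoms: bis(pinacolato)diboron, CC1(C)OB(OC1(C)C)B1OC(C)(C)C(C)(C)O1
Why: Miyaura borylation of the aryl bromide, in which the bulky electron-rich biaryl phosphine permits oxidative addition and boryl transfer at a di-ortho-substituted carbon and the weak base KOAc leaves the hindered ketone alone.

Step 8
Reactants: 7 (2R)-7-(benzyloxy)-2-[4-(benzyloxy)phenyl]-2H-chromen-4-yl trifluoromethanesulfonate; 13 1-[2,4,6-tris(benzyloxy)-3-(4,4,5,5-tetramethyl-1,3,2-dioxaborolan-2-yl)phenyl]dodecan-1-one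
Product: 14 1-{2,4,6-tris(benzyloxy)-3-[(2R)-7-(benzyloxy)-2-[4-(benzyloxy)phenyl]-2H-chromen-4-yl]phenyl}dodecan-1-one
Conditions: Pd(OAc)2 (cat.), SPhos, K3PO4, THF/H2O, 50 °C, dark
Reagents that add atoms: none
Why: Suzuki–Miyaura coupling of an alkenyl triflate with a hindered arylboronate under the SPhos–palladium conditions suited to di-ortho-substituted partners should form the C4–aryl bond, while the C2 centre, remote from the reacting carbon, is kept by moderate temperature and exclusion of light.

Step 9
Reactants: 14 1-{2,4,6-tris(benzyloxy)-3-[(2R)-7-(benzyloxy)-2-[4-(benzyloxy)phenyl]-2H-chromen-4-yl]phenyl}dodecan-1-one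
Product: 15 1-{2,4,6-trihydroxy-3-[(2R,4R)-7-hydroxy-2-(4-hydroxyphenyl)-3,4-dihydro-2H-chromen-4-yl]phenyl}dodecan-1-one
Conditions: H2 (1 atm), 10% Pd/C, EtOAc/MeOH, rt
Reagents that add atoms: none
Why: Heterogeneous hydrogenation should add hydrogen to C3=C4 from the face of ring C opposite to ring B, so the new C4–H is anti to ring B and ring D ends up cis to it (4R), while hydrogenolysis of the five benzyl ethers occurs in the same operation and the hydrogen-bonded aryl ketone should not be reduced under neutral conditions.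

**Compound list**

1 | 1-(2-fluoro-4-hydroxyphenyl)ethan-1-one | CC(=O)c1ccc(O)cc1F | starting material
2 | 1-[4-(benzyloxy)-2-fluorophenyl]ethan-1-one | CC(=O)c1ccc(OCc2ccccc2)cc1F | intermediate
3 | methyl 4-(benzyloxy)benzoate | COC(=O)c1ccc(OCc2ccccc2)cc1 | starting material
4 | potassium diketonate: potassium enolate of 1-[4-(benzyloxy)-2-fluorophenyl]-3-[4-(benzyloxy)phenyl]propane-1,3-dione (not isolated) | [K+].[O-]C(=CC(=O)c1ccc(OCc2ccccc2)cc1F)c1ccc(OCc2ccccc2)cc1 | intermediate
5 | 7-(benzyloxy)-2-[4-(benzyloxy)phenyl]-4H-chromen-4-one | O=c1cc(-c2ccc(OCc3ccccc3)cc2)oc2cc(OCc3ccccc3)ccc12 | intermediate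
6 | (2R)-7-(benzyloxy)-2-[4-(benzyloxy)phenyl]-2,3-dihydro-4H-chromen-4-one | O=C1C[C@H](c2ccc(OCc3ccccc3)cc2)Oc2cc(OCc3ccccc3)ccc12 | intermediate
7 | (2R)-7-(benzyloxy)-2-[4-(benzyloxy)phenyl]-2H-chromen-4-yl trifluoromethanesulfonate | O=S(=O)(OC1=C[C@H](c2ccc(OCc3ccccc3)cc2)Oc2cc(OCc3ccccc3)ccc12)C(F)(F)F | intermediate
8 | 1,3,5-tris(benzyloxy)benzene | c1ccc(COc2cc(OCc3ccccc3)cc(OCc3ccccc3)c2)cc1 | starting material
9 | dodecanoic acid | CCCCCCCCCCCC(=O)O | starting material
10 | mixed anhydride: dodecanoic trifluoroacetic anhydride (not isolated) | CCCCCCCCCCCC(=O)OC(=O)C(F)(F)F | intermediate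
11 | 1-[2,4,6-tris(benzyloxy)phenyl]dodecan-1-one | CCCCCCCCCCCC(=O)c1c(OCc2ccccc2)cc(OCc2ccccc2)cc1OCc1ccccc1 | intermediate
12 | 1-[2,4,6-tris(benzyloxy)-3-bromophenyl]dodecan-1-one | CCCCCCCCCCCC(=O)c1c(OCc2ccccc2)cc(OCc2ccccc2)c(Br)c1OCc1ccccc1 | intermediate
13 | 1-[2,4,6-tris(benzyloxy)-3-(4,4,5,5-tetramethyl-1,3,2-dioxaborolan-2-yl)phenyl]dodecan-1-one | CCCCCCCCCCCC(=O)c1c(OCc2ccccc2)cc(OCc2ccccc2)c(B2OC(C)(C)C(C)(C)O2)c1OCc1ccccc1 | intermediate
14 | 1-{2,4,6-tris(benzyloxy)-3-[(2R)-7-(benzyloxy)-2-[4-(benzyloxy)phenyl]-2H-chromen-4-yl]phenyl}dodecan-1-one | CCCCCCCCCCCC(=O)c1c(OCc2ccccc2)cc(OCc2ccccc2)c(C2=C[C@H](c3ccc(OCc4ccccc4)cc3)Oc3cc(OCc4ccccc4)ccc32)c1OCc1ccccc1 | intermediate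
15 | 1-{2,4,6-trihydroxy-3-[(2R,4R)-7-hydroxy-2-(4-hydroxyphenyl)-3,4-dihydro-2H-chromen-4-yl]phenyl}dodecan-1-one | CCCCCCCCCCCC(=O)c1c(O)cc(O)c([C@@H]2C[C@H](c3ccc(O)cc3)Oc3cc(O)ccc32)c1O | target

**Step count**

Total step count: 9 steps.
Longest linear sequence: 6 steps (steps 1, 2, 3, 4, 8, 9; compounds 1, 2, 5, 6, 7, 14, 15). The branch from 8 (steps 5, 6, 7, 8, 9) is 5 steps.

**Steps most likely to fail and fallbacks**

Step 8. The electron-rich, di-ortho-alkoxy boronate 13 may lose boron by protodeboronation faster than it transmetalates to the hindered alkenylpalladium species. The 2H-chromene may also lose its C2 configuration by reversible electrocyclic ring opening if heated or exposed to light. The fallback reverses the roles of the partners and sets out from triflate 7. Miyaura borylation (B2pin2, PdCl2(dppf), KOAc, 1,4-dioxane, 80 °C) would give (2R)-7-(benzyloxy)-2-[4-(benzyloxy)phenyl]-4-(4,4,5,5-tetramethyl-1,3,2-dioxaborolan-2-yl)-2H-chromene F3, an unhindered alkenylboronate. This would then be coupled with the aryl bromide 12 (Pd(OAc)2, SPhos, K3PO4, toluene/H2O, 60 °C), so that boron never sits on ring D. The fallback comes back to the route at 14.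

Step 3. Face discrimination at C2 may be insufficient, and the C4 carbonyl may be reduced further once the C2=C3 bond is saturated. The fallback sets out from flavone 5 and replaces asymmetric hydrogenation by resolution. Conjugate reduction with LiBH(s-Bu)3 (THF, −78 °C, then NH4Cl) would give racemic 7-(benzyloxy)-2-[4-(benzyloxy)phenyl]-2,3-dihydro-4H-chromen-4-one F1. Kinetic resolution by asymmetric transfer hydrogenation (RuCl(p-cymene)[TsDPEN] in the antipode that consumes the 2S ketone, HCO2H/Et3N, EtOAc, rt) should reduce the unwanted enantiomer to the cis alcohol (2S,4S)-7-(benzyloxy)-2-[4-(benzyloxy)phenyl]-3,4-dihydro-2H-chromen-4-ol F2, which is removed by chromatography. The unreacted ketone is 6, where the fallback rejoins the route.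

Step 9. Facial selectivity at the hindered trisubstituted C3=C4 bond may be poor, and the allylic, benzylic C2–O1 bond may be hydrogenolysed before the alkene is saturated. The fallback sets out from 14 and separates the two events. Ionic hydrogenation (Et3SiH, CF3CO2H, CH2Cl2, −40 °C) protonates C3, and hydride is delivered to the C4 cation, which is stabilised by O1 and the C7 oxygen, on the face anti to ring B. This should give 1-{2,4,6-tris(benzyloxy)-3-[(2R,4R)-7-(benzyloxy)-2-[4-(benzyloxy)phenyl]-3,4-dihydro-2H-chromen-4-yl]phenyl}dodecan-1-one F4. Hydrogenolysis of the benzyl ethers on the saturated flavan (H2, Pd(OH)2/C, EtOAc/MeOH, rt) then comes back to the route at 15.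

**Further compounds**

F1 | step 3 | racemic 7-(benzyloxy)-2-[4-(benzyloxy)phenyl]-2,3-dihydro-4H-chromen-4-one | O=C1CC(c2ccc(OCc3ccccc3)cc2)Oc2cc(OCc3ccccc3)ccc12
F2 | step 3 | (2S,4S)-7-(benzyloxy)-2-[4-(benzyloxy)phenyl]-3,4-dihydro-2H-chromen-4-ol | O[C@H]1C[C@@H](c2ccc(OCc3ccccc3)cc2)Oc2cc(OCc3ccccc3)ccc21
F3 | step 8 | (2R)-7-(benzyloxy)-2-[4-(benzyloxy)phenyl]-4-(4,4,5,5-tetramethyl-1,3,2-dioxaborolan-2-yl)-2H-chromene | CC1(C)OB(OC1(C)C)C1=C[C@H](c2ccc(OCc3ccccc3)cc2)Oc2cc(OCc3ccccc3)ccc12
F4 | step 9 | 1-{2,4,6-tris(benzyloxy)-3-[(2R,4R)-7-(benzyloxy)-2-[4-(benzyloxy)phenyl]-3,4-dihydro-2H-chromen-4-yl]phenyl}dodecan-1-one | CCCCCCCCCCCC(=O)c1c(OCc2ccccc2)cc(OCc2ccccc2)c([C@@H]2C[C@H](c3ccc(OCc4ccccc4)cc3)Oc3cc(OCc4ccccc4)ccc32)c1OCc1ccccc1
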